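Assumption: compounds 1 and 11, the alkyl halides, DMF and mCPBA are purchased; the ether protecting groups are a free choice, so ring A and ring D carry benzyl ethers and allyl serves as the temporary mask during chain growth.

## Structural features

Tetraphlorethol C (19) is an achiral, linear tetramer of phloroglucinol: four benzene rings (A to D) joined only by three diaryl ether oxygens, with nine free phenolic hydroxyls, no stereocentre and no carbon–carbon bond between rings. Ring A is a 3,5-dihydroxyphenyl group bound through oxygen to C1 of ring B; ring B is bound through its C4 oxygen to C1 of ring C, and ring C through its C4 oxygen to C1 of ring D, whose C4 carries the last hydroxyl. In each of rings B, C and D the ether-bearing C1 is flanked by hydroxyls at C2 and C6. Every inter-ring bond therefore ends on a di-ortho-oxygenated, electron-rich carbon, a hindered and deactivated site for copper- or palladium-mediated etherification, and this is the real difficulty. The free polyphenol is fragile: it is oxidised by air, fastest in base, and rings A and D are phloroglucinol-type, strongly nucleophilic at carbon and acid-sensitive at their ether bonds, so the last unmasking should be neutral. The key step exploits the C2/C6 oxygenation of rings B, C and D: carried as formyl groups, these six positions make C1 electron-poor enough to take a phenoxide by fluoride displacement, and each C–CHO bond is later exchanged for a C–O bond by aryl migration. One latent incompatibility follows: an electron-rich ring A held through oxygen next to a ring B formyl group can close to a xanthenol under Lewis or strong Brønsted acid, so no such acid is used while both are present.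

## Logic of the disconnections

19 to 18: the three benzyl–oxygen bonds (two on ring A, one at C4 of ring D) are cut. Hydrogenolysis is then the only operation performed on the free nonaphenol, and it is neutral. The demand is that 18 holds nothing else reducible and that the benzyl ethers survive every earlier step.

18 to 16 (through 17): the six aryl C–O bonds at C2 and C6 of rings B, C and D are replaced by six aryl C–CHO bonds. This turns six donors into six acceptors, which makes the three ether disconnections below possible, and removes six hydroxyls from the protecting-group problem. The forward step must give aryl and not hydride migration at all six sites, spare ring A and the benzyl ethers, and release the phenols without base or air damage.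

16 to 15 and 10: the bond from the C4 oxygen of ring C to C1 of ring D is cut. C1 of ring D lies between two formyl groups, so a fluoride there is displaced without a metal. This splits off a monomer. The weakly nucleophilic diformyl phenoxide must attack the fluoride faster than it exchanges aryloxy groups at the other formyl-flanked ether carbons.

15 to 14, then 14 to 13 and 9: the allyl–oxygen bond is cut, then the bond from the C4 oxygen of ring B to C1 of ring C. Allyl is chosen as the temporary mask because zerovalent palladium removes it under neutral conditions. A Lewis acid strong enough to cleave a simple alkyl ether would drive ring A onto a neighbouring formyl group. The demand is an allyl acceptor that touches neither aldehydes nor activated ethers.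

13 to 12, then 12 to 11 and 9: the same pair of cuts gives the first ether bond, from the ring A oxygen to C1 of ring B. The ambident, electron-rich phenoxide of 11 must react at oxygen and not at carbon.

9 and 10 to 8: the O–allyl and O–benzyl bonds are cut, so one phenol supplies both monomers. The alkylation must outrun self-condensation of the fluoro phenoxide with its own product.

8 to 7, 7 to 2, 2 to 1: the O–isopropyl bond is cut first. A Lewis acid is acceptable at this stage because no electron-rich ring is present. Then the two C–CHO bonds beside fluorine are cut, which requires metalation next to fluorine rather than next to the ether oxygen, with the first formyl group carried through the second metalation in masked form. The last cut is the O-alkylation of 1.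

## Other disconnections considered

Alternative 1: Two carbon–carbon bonds of ring A are cut, so that ring A comes from the four carbons of 3-ethoxycyclobut-2-en-1-one A2 and the two alkyne carbons of the aryl ethynyl ether A1 built on a permethylated B–C–D unit.
- Forward step: heating opens A2 to a vinylketene, which adds to A1 in a [2+2] sense; the new cyclobutenone opens and closes by 6π electrocyclisation to the phenol A3 (Danheiser benzannulation).
- In favour: the 1,3,5-oxygen pattern is fixed by ketene/ynol ether polarity, the three oxygens of ring A arrive differentiated, and the conditions are neutral and oxidant-free.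
- Against: ring A is the one ring that can be bought with the right pattern (11), so the annulation addresses no real difficulty. The three hindered ethers of rings B to D must still be made first. A1 is a terminal alkynyl ether on a di-ortho-substituted oxygen, a labile class that needs strong base to prepare. A3 needs seven methyl ethers and one ethyl ether cleaved on phloroglucinol-type rings, the harshest possible endgame.
- Comparison: on structure it forms one ring and none of the difficult bonds, against six C–O bonds on three rings in the chosen step. On mechanism it is the better of the two, since a pericyclic cascade has no competing migration and no oxidant near electron-rich rings. On step economy it is longer, because trimer assembly, ethynylation, annulation and eightfold dealkylation exceed the twelve steps chosen here.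

Alternative 2: One carbon–carbon bond of ring A is cut so that its six carbons come from the 4-aryloxy-6-methyl-2H-pyran-2-one A4.
- Forward step: Mg(OMe)2 in methanol opens the lactone to a methyl ester, the enolate of the freed methyl ketone attacks that ester (Claisen-type carbocyclisation), and enolisation gives the resorcinol A5.
- In favour: ring A appears with both hydroxyls free. On this point it is better than the chosen plan, which carries two benzyl ethers on ring A through eight steps. The reagents are cheap and mild.
- Against: A4 needs a hindered di-ortho-methoxy phenol attached at C4 of the pyranone. That aryloxy group is a vinylogous aryl ester, so methoxide can add at C4 and expel the trimer phenoxide before or after ring opening. The difficult ethers are again not addressed, and seven methyl ethers must then be cleaved beside a free resorcinol.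
- Comparison: on structure it builds one ring that needs no building. On mechanism it is an ionic condensation without oxidant, equal to the chosen step in mildness but with a leaving-group problem of its own. On step economy it is longer.

Alternative 3: Two carbon–carbon bonds of ring D are cut, so that ring D comes from the three carbons of the aryloxymalonate A6 and the three central carbons of dimethyl 3-oxopentanedioate A7.
- Forward step: NaOMe promotes a double Claisen condensation, each methylene of A7 being acylated by one ester of A6, and enolisation gives the phloroglucinol diester A8.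
- In favour: the ring D ether oxygen is attached to an sp3 malonate carbon and not to a di-ortho-substituted arene carbon. For that one bond it is better than the chosen plan. Ring D also arrives with three free hydroxyls and no regiochemical question.
- Against: the C–H of A6 is its most acidic site, and once deprotonated its esters are poor acyl acceptors, so the twofold condensation fights retro-Claisen and O-acylation. A8 then needs ester hydrolysis, double decarboxylation and sixfold demethylation on a free phloroglucinol. The A–B–C unit with two hindered ethers must be made beforehand.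
- Comparison: on structure it makes one ring and leaves two of the three difficult ethers to other chemistry. On mechanism it is a classical condensation, equal to the chosen step in the simplicity of its reagents but in doubt over the reversed polarity of A6. On step economy it is clearly longer after the key step.

Key step: step 11

## Route

Step 1
Reactants: 1 4-fluorophenol
Product: 2 1-fluoro-4-(propan-2-yloxy)benzene
Conditions: 2-bromopropane, K2CO3, DMF, 60 °C
Reagents that add atoms: 2-bromopropane, CC(C)Br
Why: Williamson ether synthesis; the phenoxide displaces bromide from the secondary halide, used in excess to offset competing elimination. The bulky isopropyl ether is stable to alkyllithiums and a poor director of metalation, which the next step needs.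

Step 2
Reactants: 2 1-fluoro-4-(propan-2-yloxy)benzene
Product: 7 2-fluoro-5-(propan-2-yloxy)benzene-1,3-dicarbaldehyde, via aryllithium 3 (not isolated), via lithium amino alkoxide 4 (not isolated), via ring-lithiated amino alkoxide 5 (not isolated), via dilithium bis(amino alkoxide) 6 (not isolated)
Conditions: s-BuLi (1.05 equiv), PMDTA, THF, −78 °C; DMF (1.05 equiv); s-BuLi (1.2 equiv), −78 °C; DMF; inverse quench into cold aq. HCl
Reagents that add atoms: N,N-dimethylformamide, CN(C)C=O
Why: Directed ortho-metalation and formylation with DMF, done twice in one flask: with the base saturated by PMDTA, coordination to the hindered isopropoxy oxygen is suppressed and the most acidic C–H, the one beside fluorine, is removed. The DMF adduct 4 is a tetrahedral lithium amino alkoxide that is inert to s-BuLi and masks the first aldehyde, so the second fluorine-adjacent C–H can be metalated and formylated. Holding −78 °C prevents LiF loss to an aryne, and the inverse acidic quench protonates dimethylamine as it is released so that it cannot displace the doubly activated fluoride.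

Step 3
Reactants: 7 2-fluoro-5-(propan-2-yloxy)benzene-1,3-dicarbaldehyde
Product: 8 2-fluoro-5-hydroxybenzene-1,3-dicarbaldehyde
Conditions: BCl3, CH2Cl2, −78 → 0 °C; then H2O
Reagents that add atoms: none
Why: Lewis-acid dealkylation of a secondary alkyl aryl ether: chloride attacks the isopropyl carbon of the boron-bound ether, and hydrolysis frees the phenol. The aryl fluoride is inert and the aldehydes return from their boron adducts on work-up. A Lewis acid is safe here because no electron-rich ring is yet in the molecule.

Step 4
Reactants: 8 2-fluoro-5-hydroxybenzene-1,3-dicarbaldehyde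
Product: 9 2-fluoro-5-(prop-2-en-1-yloxy)benzene-1,3-dicarbaldehyde
Conditions: allyl bromide (3 equiv), K2CO3, acetone, rt
Reagents that add atoms: allyl bromide, C=CCBr
Why: Williamson O-allylation; the reactive halide in excess, at room temperature in a weakly polar solvent, should alkylate the phenoxide well before it can displace the fluoride of another molecule.

Step 5
Reactants: 8 2-fluoro-5-hydroxybenzene-1,3-dicarbaldehyde
Product: 10 5-(benzyloxy)-2-fluorobenzene-1,3-dicarbaldehyde
Conditions: BnBr, K2CO3, acetone, rt
Reagents that add atoms: benzyl bromide, BrCc1ccccc1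
Why: Williamson O-benzylation under the same mild conditions as step 4; it supplies the ring D monomer with its permanent, hydrogenolysable ether.

Step 6
Reactants: 11 3,5-bis(benzyloxy)phenol; 9 2-fluoro-5-(prop-2-en-1-yloxy)benzene-1,3-dicarbaldehyde
Product: 12 2-[3,5-bis(benzyloxy)phenoxy]-5-(prop-2-en-1-yloxy)benzene-1,3-dicarbaldehyde
Conditions: K2CO3, DMF, 50 °C
Reagents that add atoms: none
Why: Nucleophilic aromatic substitution: the phenoxide adds to the fluorine-bearing carbon, the Meisenheimer adduct is stabilised by both ortho formyl groups, and fluoride leaves. A potassium phenoxide in a dipolar aprotic solvent reacts at oxygen with this hard electrophilic carbon, and the basic medium gives ring A no chance to close onto a formyl group.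

Step 7
Reactants: 12 2-[3,5-bis(benzyloxy)phenoxy]-5-(prop-2-en-1-yloxy)benzene-1,3-dicarbaldehyde
Product: 13 2-[3,5-bis(benzyloxy)phenoxy]-5-hydroxybenzene-1,3-dicarbaldehyde
Conditions: Pd(PPh3)4 (5 mol %), TolSO2Na, THF/MeOH, rt; then aq. HCl to pH 4
Reagents that add atoms: none
Why: Tsuji–Trost deallylation: zerovalent palladium ionises the allyl ether of this acidic phenol to a π-allyl complex, and the soft sulfinate takes the allyl group as a sulfone. The medium is neutral and free of Lewis acid, amine and alkoxide, so formyl groups, the activated diaryl ether, benzyl ethers and the ring A/formyl pair are left alone.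

Step 8
Reactants: 13 2-[3,5-bis(benzyloxy)phenoxy]-5-hydroxybenzene-1,3-dicarbaldehyde; 9 2-fluoro-5-(prop-2-en-1-yloxy)benzene-1,3-dicarbaldehyde
Product: 14 2-[3,5-bis(benzyloxy)phenoxy]-5-[2,6-diformyl-4-(prop-2-en-1-yloxy)phenoxy]benzene-1,3-dicarbaldehyde
Conditions: K2CO3, DMF, 60 °C
Reagents that add atoms: none
Why: Nucleophilic aromatic substitution as in step 6; fluoride is a far better activator of the addition step than aryloxide, so with a slight excess of 9 the phenoxide should take the fluoride before it exchanges aryloxy groups at the formyl-flanked ether carbon.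

Step 9
Reactants: 14 2-[3,5-bis(benzyloxy)phenoxy]-5-[2,6-diformyl-4-(prop-2-en-1-yloxy)phenoxy]benzene-1,3-dicarbaldehyde
Product: 15 2-[3,5-bis(benzyloxy)phenoxy]-5-(2,6-diformyl-4-hydroxyphenoxy)benzene-1,3-dicarbaldehyde
Conditions: Pd(PPh3)4 (5 mol %), TolSO2Na, THF/MeOH, rt; then aq. HCl to pH 4
Reagents that add atoms: none
Why: Tsuji–Trost deallylation as in step 7, with the same tolerance of the four formyl groups and two activated ether bonds.

Step 10
Reactants: 15 2-[3,5-bis(benzyloxy)phenoxy]-5-(2,6-diformyl-4-hydroxyphenoxy)benzene-1,3-dicarbaldehyde; 10 5-(benzyloxy)-2-fluorobenzene-1,3-dicarbaldehyde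
Product: 16 2-[3,5-bis(benzyloxy)phenoxy]-5-{4-[4-(benzyloxy)-2,6-diformylphenoxy]-2,6-diformylphenoxy}benzene-1,3-dicarbaldehyde
Conditions: K2CO3, DMF, 60 °C
Reagents that add atoms: none
Why: Nucleophilic aromatic substitution as in steps 6 and 8; it completes the chain and places the hydrogenolysable benzyl ether at C4 of ring D.

Step 11
Reactants: 16 2-[3,5-bis(benzyloxy)phenoxy]-5-{4-[4-(benzyloxy)-2,6-diformylphenoxy]-2,6-diformylphenoxy}benzene-1,3-dicarbaldehyde
Product: 18 2-[3,5-bis(benzyloxy)phenoxy]-5-{4-[4-(benzyloxy)-2,6-dihydroxyphenoxy]-2,6-dihydroxyphenoxy}benzene-1,3-diol, via hexaformate 17 (not isolated)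
Conditions: mCPBA (9 equiv), Na2HPO4, CH2Cl2, 0 °C → rt; then MeOH, Et3N (cat.), argon, 0 °C
Reagents that add atoms: 3-chloroperbenzoic acid, OOC(=O)c1cccc(Cl)c1
Why: Baeyer–Villiger oxidation of aryl aldehydes (the peracid form of the Dakin reaction): mCPBA adds to each formyl carbon to give a Criegee adduct, and the aryl carbon shifts from carbon to the peroxide oxygen as 3-chlorobenzoate leaves, so each C–CHO bond becomes a C–O–CHO bond at the same ring position. The closest known reaction is the peracid oxidation of ortho-alkoxy and ortho-aryloxy benzaldehydes to aryl formates; here it is asked of six formyl groups of one type in one molecule. No ring is closed and no stereocentre is made. The selectivity needed is aryl over hydride migration at every site: each migrating carbon (C2 or C6 of rings B, C and D) has the ether oxygen of C1 directly ortho to it, whose lone pair stabilises the electron-poor migrating terminus, and the Na2HPO4 buffer keeps out strong acid or base that would favour the acid-forming hydride shift. Each formate replaces an acceptor by a weak donor on the same ring, so the second migration on a ring should be no slower than the first, while the formates keep the emerging rings too electron-poor for further peracid attack. The buffer also denies the ring A/ring B formyl pair the acid needed for xanthenol closure, and the benzyl ethers are inert to peracid. Surplus peracid is reduced (aq. Na2S2O3 wash) before the methanol stage, where catalytic Et3N passes the six formyl groups to methanol under argon and frees the six phenols without exposing them to oxidant or strong base.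

Step 12
Reactants: 18 2-[3,5-bis(benzyloxy)phenoxy]-5-{4-[4-(benzyloxy)-2,6-dihydroxyphenoxy]-2,6-dihydroxyphenoxy}benzene-1,3-diol
Product: 19 tetraphlorethol C, 2-{4-[4-(3,5-dihydroxyphenoxy)-3,5-dihydroxyphenoxy]-3,5-dihydroxyphenoxy}benzene-1,3,5-triol
Conditions: H2 (1 atm), Pd/C, MeOH/EtOAc, rt
Reagents that add atoms: none
Why: Catalytic hydrogenolysis of three aryl benzyl ethers; the conditions are neutral, the only co-product is toluene, and the arenes, diaryl ethers and free phenols are untouched, so the air-sensitive nonaphenol is obtained by filtration and evaporation under inert gas.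

## Compound list

1 | 4-fluorophenol | Oc1ccc(F)cc1 | starting material
2 | 1-fluoro-4-(propan-2-yloxy)benzene | CC(C)Oc1ccc(F)cc1 | intermediate
3 | [2-fluoro-5-(propan-2-yloxy)phenyl]lithium | CC(C)Oc1ccc(F)c([Li])c1 | intermediate (not isolated)
4 | lithium (dimethylamino)[2-fluoro-5-(propan-2-yloxy)phenyl]methanolate (racemic) | CC(C)Oc1ccc(F)c(c1)C(O[Li])N(C)C | intermediate (not isolated)
5 | lithium (dimethylamino)[2-fluoro-3-lithio-5-(propan-2-yloxy)phenyl]methanolate (racemic) | CC(C)Oc1cc([Li])c(F)c(c1)C(O[Li])N(C)C | intermediate (not isolated)
6 | dilithium [2-fluoro-5-(propan-2-yloxy)-1,3-phenylene]bis[(dimethylamino)methanolate] (stereoisomer mixture) | CC(C)Oc1cc(C(O[Li])N(C)C)c(F)c(c1)C(O[Li])N(C)C | intermediate (not isolated)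
7 | 2-fluoro-5-(propan-2-yloxy)benzene-1,3-dicarbaldehyde | CC(C)Oc1cc(C=O)c(F)c(C=O)c1 | intermediate
8 | 2-fluoro-5-hydroxybenzene-1,3-dicarbaldehyde | Oc1cc(C=O)c(F)c(C=O)c1 | intermediate
9 | 2-fluoro-5-(prop-2-en-1-yloxy)benzene-1,3-dicarbaldehyde | C=CCOc1cc(C=O)c(F)c(C=O)c1 | intermediate
10 | 5-(benzyloxy)-2-fluorobenzene-1,3-dicarbaldehyde | O=Cc1cc(OCc2ccccc2)cc(C=O)c1F | intermediate
11 | 3,5-bis(benzyloxy)phenol | Oc1cc(OCc2ccccc2)cc(OCc2ccccc2)c1 | starting material
12 | 2-[3,5-bis(benzyloxy)phenoxy]-5-(prop-2-en-1-yloxy)benzene-1,3-dicarbaldehyde | C=CCOc1cc(C=O)c(Oc2cc(OCc3ccccc3)cc(OCc3ccccc3)c2)c(C=O)c1 | intermediate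
13 | 2-[3,5-bis(benzyloxy)phenoxy]-5-hydroxybenzene-1,3-dicarbaldehyde | Oc1cc(C=O)c(Oc2cc(OCc3ccccc3)cc(OCc3ccccc3)c2)c(C=O)c1 | intermediate
14 | 2-[3,5-bis(benzyloxy)phenoxy]-5-[2,6-diformyl-4-(prop-2-en-1-yloxy)phenoxy]benzene-1,3-dicarbaldehyde | C=CCOc1cc(C=O)c(Oc2cc(C=O)c(Oc3cc(OCc4ccccc4)cc(OCc4ccccc4)c3)c(C=O)c2)c(C=O)c1 | intermediate
15 | 2-[3,5-bis(benzyloxy)phenoxy]-5-(2,6-diformyl-4-hydroxyphenoxy)benzene-1,3-dicarbaldehyde | Oc1cc(C=O)c(Oc2cc(C=O)c(Oc3cc(OCc4ccccc4)cc(OCc4ccccc4)c3)c(C=O)c2)c(C=O)c1 | intermediate
16 | 2-[3,5-bis(benzyloxy)phenoxy]-5-{4-[4-(benzyloxy)-2,6-diformylphenoxy]-2,6-diformylphenoxy}benzene-1,3-dicarbaldehyde | c1ccccc1COc1cc(OCc2ccccc2)cc(Oc2c(C=O)cc(Oc3c(C=O)cc(Oc4c(C=O)cc(OCc5ccccc5)cc4C=O)cc3C=O)cc2C=O)c1 | intermediate (key-step precursor)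
17 | 2-[3,5-bis(benzyloxy)phenoxy]-5-{4-[4-(benzyloxy)-2,6-bis(formyloxy)phenoxy]-2,6-bis(formyloxy)phenoxy}-1,3-phenylene diformate | c1ccccc1COc1cc(OCc2ccccc2)cc(Oc2c(OC=O)cc(Oc3c(OC=O)cc(Oc4c(OC=O)cc(OCc5ccccc5)cc4OC=O)cc3OC=O)cc2OC=O)c1 | intermediate (not isolated)
18 | 2-[3,5-bis(benzyloxy)phenoxy]-5-{4-[4-(benzyloxy)-2,6-dihydroxyphenoxy]-2,6-dihydroxyphenoxy}benzene-1,3-diol (tetraphlorethol C 3,5-di-O-benzyl (ring A) 4-O-benzyl (ring D) ether) | c1ccccc1COc1cc(OCc2ccccc2)cc(Oc2c(O)cc(Oc3c(O)cc(Oc4c(O)cc(OCc5ccccc5)cc4O)cc3O)cc2O)c1 | intermediate (key-step product)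
19 | tetraphlorethol C, 2-{4-[4-(3,5-dihydroxyphenoxy)-3,5-dihydroxyphenoxy]-3,5-dihydroxyphenoxy}benzene-1,3,5-triol | Oc1cc(O)cc(Oc2c(O)cc(Oc3c(O)cc(Oc4c(O)cc(O)cc4O)cc3O)cc2O)c1 | target

## Step count and least certain steps

Total: 12 steps. Longest linear sequence: 11 steps (1, 2, 3, 4, 6, 7, 8, 9, 10, 11, 12, counted from compound 1); step 5 is a one-step branch from 8.

**Step 11 (key step).** The likeliest failure is hydride migration in one or more of the six Criegee adducts, which would divert material irreversibly to carboxylic acids. Each migrating carbon has only one ortho oxygen donor and also feels a meta formyl group. Incomplete conversion to mixed formyl/formate species, slow closure of ring A onto a ring B formyl group in the acidic medium, and electrophilic hydroxylation of ring A by surplus peracid are further risks. The fallback removes the competition by exchanging hydrogen for methyl, the poorest migrating group. It sets out from 16 and returns at 18.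
- MeMgBr in THF at −78 °C would add to all six formyl groups to give the hexakis(1-hydroxyethyl) compound F1, a diastereomer mixture whose stereocentres are erased in the next operation.
- Dess–Martin periodinane would oxidise F1 to the hexaacetyl compound F2.
- mCPBA, buffered as in step 11, would convert the six aryl methyl ketones to the hexaacetate F3, since aryl migrates in preference to methyl.
- K2CO3 in degassed MeOH would cleave F3 to 18.

**Step 2.** The second metalation may go to the carbon between the masked formyl group and the ether oxygen instead of the carbon beside fluorine. The ortho-fluoro aryllithiums can also lose LiF if the temperature rises, and dimethylamine can displace the activated fluoride during the quench. The fallback screens both oxygen-adjacent positions with a bulky silyl ether. It sets out from 1 and returns at 8, bypassing 2 to 7.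
- TIPSCl and imidazole in DMF would give (4-fluorophenoxy)tri(propan-2-yl)silane F4.
- The same telescoped metalation–formylation would pass through the aryllithium F5, the lithium amino alkoxide F6, its ring-lithiated form F7 and the dilithium bis(amino alkoxide) F8 to 2-fluoro-5-{[tri(propan-2-yl)silyl]oxy}benzene-1,3-dicarbaldehyde F9.
- KHF2 in MeOH, a weakly acidic fluoride source that does not build up phenoxide, would release 8.

**Step 10 (the same concern applies to step 8).** Displacement may be slow because the phenoxide is weakly nucleophilic and the fluoride partner carries a para alkoxy donor. The heating then needed would let the phenoxide exchange aryloxy groups at the formyl-flanked ether carbons and scramble the chain. The fallback is a convergent assembly in which the last coupling meets a more electrophilic fluoride. It sets out from 8 (with 10 and 13 as partners) and returns at 16, bypassing 14 and 15.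
- Ethylene glycol with TsOH in toluene would convert 8 to 4-fluoro-3,5-bis(1,3-dioxolan-2-yl)phenol F10, whose own fluoride is no longer activated.
- The phenoxide of F10 with 10 (K2CO3, DMF) would give 5-(benzyloxy)-2-[4-fluoro-3,5-bis(1,3-dioxolan-2-yl)phenoxy]benzene-1,3-dicarbaldehyde F11.
- Aqueous HCl in THF, harmless because no electron-rich ring is present, would unmask 5-(benzyloxy)-2-(4-fluoro-3,5-diformylphenoxy)benzene-1,3-dicarbaldehyde F12.
- The fluoride of F12 is para to an aryloxy group instead of an alkoxy group and should be displaced by the phenoxide of 13 under mild conditions to give 16.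

**Step 7 (and step 9).** Allyl transfer may stall through return of the allyl group to the phenoxide or reversible addition of sulfinate to formyl groups, or the catalyst may be held by the product. The fallback exchanges the palladium-labile mask for an oxidatively labile one. It sets out from 8 and returns at 13, and in the second cycle at 15.
- PMBCl and K2CO3 in acetone would convert 8 to 2-fluoro-5-[(4-methoxyphenyl)methoxy]benzene-1,3-dicarbaldehyde F13.
- Coupling of F13 with 11 as in step 6 would give 2-[3,5-bis(benzyloxy)phenoxy]-5-[(4-methoxyphenyl)methoxy]benzene-1,3-dicarbaldehyde F14.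
- DDQ in CH2Cl2/water at pH 7 would release 13.
- Coupling of 13 with F13 would likewise give the PMB ether F15 of 15, cleaved in the same way to 15.

## Further compounds

F1 | step 11 | hexakis(1-hydroxyethyl) analogue of 16 (each CHO replaced by CH(OH)CH3; diastereomer mixture, configuration not defined) | c1ccccc1COc1cc(OCc2ccccc2)cc(Oc2c(C(C)O)cc(Oc3c(C(C)O)cc(Oc4c(C(C)O)cc(OCc5ccccc5)cc4C(C)O)cc3C(C)O)cc2C(C)O)c1
F2 | step 11 | hexaacetyl analogue of 16 (each CHO replaced by COCH3) | c1ccccc1COc1cc(OCc2ccccc2)cc(Oc2c(C(C)=O)cc(Oc3c(C(C)=O)cc(Oc4c(C(C)=O)cc(OCc5ccccc5)cc4C(C)=O)cc3C(C)=O)cc2C(C)=O)c1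
F3 | step 11 | hexaacetate of 18 | c1ccccc1COc1cc(OCc2ccccc2)cc(Oc2c(OC(C)=O)cc(Oc3c(OC(C)=O)cc(Oc4c(OC(C)=O)cc(OCc5ccccc5)cc4OC(C)=O)cc3OC(C)=O)cc2OC(C)=O)c1
F4 | step 2 | (4-fluorophenoxy)tri(propan-2-yl)silane | CC(C)[Si](C(C)C)(C(C)C)Oc1ccc(F)cc1
F5 | step 2 | (2-fluoro-5-{[tri(propan-2-yl)silyl]oxy}phenyl)lithium | CC(C)[Si](C(C)C)(C(C)C)Oc1ccc(F)c([Li])c1
F6 | step 2 | lithium (dimethylamino)(2-fluoro-5-{[tri(propan-2-yl)silyl]oxy}phenyl)methanolate (racemic) | CC(C)[Si](C(C)C)(C(C)C)Oc1ccc(F)c(c1)C(O[Li])N(C)C
F7 | step 2 | lithium (dimethylamino)(2-fluoro-3-lithio-5-{[tri(propan-2-yl)silyl]oxy}phenyl)methanolate (racemic) | CC(C)[Si](C(C)C)(C(C)C)Oc1cc([Li])c(F)c(c1)C(O[Li])N(C)C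
F8 | step 2 | dilithium (2-fluoro-5-{[tri(propan-2-yl)silyl]oxy}-1,3-phenylene)bis[(dimethylamino)methanolate] (stereoisomer mixture) | CC(C)[Si](C(C)C)(C(C)C)Oc1cc(C(O[Li])N(C)C)c(F)c(c1)C(O[Li])N(C)C
F9 | step 2 | 2-fluoro-5-{[tri(propan-2-yl)silyl]oxy}benzene-1,3-dicarbaldehyde | CC(C)[Si](C(C)C)(C(C)C)Oc1cc(C=O)c(F)c(C=O)c1
F10 | step 10 | 4-fluoro-3,5-bis(1,3-dioxolan-2-yl)phenol | Oc1cc(C2OCCO2)c(F)c(C2OCCO2)c1
F11 | step 10 | 5-(benzyloxy)-2-[4-fluoro-3,5-bis(1,3-dioxolan-2-yl)phenoxy]benzene-1,3-dicarbaldehyde | O=Cc1cc(OCc2ccccc2)cc(C=O)c1Oc1cc(C2OCCO2)c(F)c(C2OCCO2)c1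
F12 | step 10 | 5-(benzyloxy)-2-(4-fluoro-3,5-diformylphenoxy)benzene-1,3-dicarbaldehyde | O=Cc1cc(OCc2ccccc2)cc(C=O)c1Oc1cc(C=O)c(F)c(C=O)c1
F13 | step 7 | 2-fluoro-5-[(4-methoxyphenyl)methoxy]benzene-1,3-dicarbaldehyde | COc1ccc(COc2cc(C=O)c(F)c(C=O)c2)cc1
F14 | step 7 | 2-[3,5-bis(benzyloxy)phenoxy]-5-[(4-methoxyphenyl)methoxy]benzene-1,3-dicarbaldehyde | COc1ccc(COc2cc(C=O)c(Oc3cc(OCc4ccccc4)cc(OCc4ccccc4)c3)c(C=O)c2)cc1
F15 | step 7 | 2-[3,5-bis(benzyloxy)phenoxy]-5-{2,6-diformyl-4-[(4-methoxyphenyl)methoxy]phenoxy}benzene-1,3-dicarbaldehyde | COc1ccc(COc2cc(C=O)c(Oc3cc(C=O)c(Oc4cc(OCc5ccccc5)cc(OCc5ccccc5)c4)c(C=O)c3)c(C=O)c2)cc1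
A1 | alternative 1 | 2-(ethynyloxy)-1,3-dimethoxy-5-[2,6-dimethoxy-4-(2,4,6-trimethoxyphenoxy)phenoxy]benzene | C#COc1c(OC)cc(Oc2c(OC)cc(Oc3c(OC)cc(OC)cc3OC)cc2OC)cc1OC
A2 | alternative 1 | 3-ethoxycyclobut-2-en-1-one | CCOC1=CC(=O)C1
A3 | alternative 1 | 3-ethoxy-5-{2,6-dimethoxy-4-[2,6-dimethoxy-4-(2,4,6-trimethoxyphenoxy)phenoxy]phenoxy}phenol | CCOc1cc(O)cc(Oc2c(OC)cc(Oc3c(OC)cc(Oc4c(OC)cc(OC)cc4OC)cc3OC)cc2OC)c1
A4 | alternative 2 | 4-{2,6-dimethoxy-4-[2,6-dimethoxy-4-(2,4,6-trimethoxyphenoxy)phenoxy]phenoxy}-6-methyl-2H-pyran-2-one | CC1=CC(Oc2c(OC)cc(Oc3c(OC)cc(Oc4c(OC)cc(OC)cc4OC)cc3OC)cc2OC)=CC(=O)O1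
A5 | alternative 2 | 5-{2,6-dimethoxy-4-[2,6-dimethoxy-4-(2,4,6-trimethoxyphenoxy)phenoxy]phenoxy}benzene-1,3-diol | Oc1cc(O)cc(Oc2c(OC)cc(Oc3c(OC)cc(Oc4c(OC)cc(OC)cc4OC)cc3OC)cc2OC)c1
A6 | alternative 3 | dimethyl 2-{4-[4-(3,5-dimethoxyphenoxy)-3,5-dimethoxyphenoxy]-3,5-dimethoxyphenoxy}propanedioate | COC(=O)C(Oc1cc(OC)c(Oc2cc(OC)c(Oc3cc(OC)cc(OC)c3)c(OC)c2)c(OC)c1)C(=O)OC
A7 | alternative 3 | dimethyl 3-oxopentanedioate | COC(=O)CC(=O)CC(=O)OC
A8 | alternative 3 | dimethyl 5-{4-[4-(3,5-dimethoxyphenoxy)-3,5-dimethoxyphenoxy]-3,5-dimethoxyphenoxy}-2,4,6-trihydroxybenzene-1,3-dicarboxylate | COC(=O)c1c(O)c(C(=O)OC)c(O)c(Oc2cc(OC)c(Oc3cc(OC)c(Oc4cc(OC)cc(OC)c4)c(OC)c3)c(OC)c2)c1O
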